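The cyclohexenone ring is cut at C2–C3 and C4–C5 (C1 = ketone, C2 = hydroxymethyl carbon, C3 = enone CH, C4 = isobutyrate carbon, C5 = isopropyl carbon, C6 = hydroxytiglate carbon). The C3–C4 edge is read as a masked cis-enediol: a Diels–Alder reaction of a 1,4-disubstituted 2-silyloxy diene (C2=C1–C6=C5) with vinylene carbonate closes the ring in one operation and fixes the cis C4–O/C5-isopropyl relationship by endo approach. The silyl enol ether left at C1=C6 then delivers the C6 oxygen (Rubottom), and the new C1 ketone expels the C3 carbonate oxygen, which leaves the C2=C3 enone and the free C4 hydroxyl. An acylative kinetic resolution installs the isobutyrate and the absolute configuration.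

Key step: step 4

Remark: ring atoms are numbered C1 to C6 as in the paragraph above; compounds 10, 11 and 12 are racemates and are written as the enantiomer that leads to the target. Aldehyde 15 is taken as a catalogue compound.

Step 1
Reactants: 1 but-3-en-2-one (methyl vinyl ketone); 2 (4-methoxyphenyl)methanol (4-methoxybenzyl alcohol, PMBOH)
Product: 3 4-[(4-methoxybenzyl)oxy]butan-2-one
Conditions: PMe3 (5 mol %), THF, rt
Reagents that add atoms: none
Why: Phosphine-catalysed oxa-Michael addition of the alcohol to the vinyl ketone, in which the phosphonium enolate deprotonates the alcohol and the alkoxide adds to a further molecule of enone, with no stereocentre formed.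

Step 2
Reactants: 3 4-[(4-methoxybenzyl)oxy]butan-2-one; 4 2-methylpropanal (isobutyraldehyde)
Product: 7 (E)-1-[(4-methoxybenzyl)oxy]-6-methylhept-4-en-3-one, via lithium aldolate 5 (not isolated), via aldol mesylate 6 (not isolated)
Conditions: LDA, THF, −78 °C; 4; then MsCl, Et3N, −78 °C → rt
Reagents that add atoms: none
Why: Aldol condensation in one flask, in which LDA deprotonates the methyl group of 3 under kinetic control, the enolate adds to 4, and mesylation of the aldolate followed by E1cB elimination should give the conjugated (E)-enone, the transient carbinol centre being lost.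

Step 3
Reactants: 7 (E)-1-[(4-methoxybenzyl)oxy]-6-methylhept-4-en-3-one
Product: 8 tert-butyl({(2Z,4E)-1-[(4-methoxybenzyl)oxy]-6-methylhepta-2,4-dien-3-yl}oxy)dimethylsilane
Conditions: TBSOTf, Et3N, CH2Cl2, −78 → 0 °C
Reagents that add atoms: tert-butyldimethylsilyl trifluoromethanesulfonate (TBSOTf), CC(C)(C)[Si](C)(C)OS(=O)(=O)C(F)(F)F
Why: Soft enolisation and O-silylation towards the α′-methylene gives the cross-conjugated silyl dienol ether, and the (Z) enol ether, with CH2OPMB next to OTBS and away from the vinyl group, should predominate, which places this group on the outside of the s-cis diene.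

Step 4
Reactants: 8 tert-butyl({(2Z,4E)-1-[(4-methoxybenzyl)oxy]-6-methylhepta-2,4-dien-3-yl}oxy)dimethylsilane; 9 1,3-dioxol-2-one (vinylene carbonate)
Product: 10 rac-5-[(tert-butyldimethylsilyl)oxy]-4-{[(4-methoxybenzyl)oxy]methyl}-7-(propan-2-yl)-3a,4,7,7a-tetrahydro-1,3-benzodioxol-2-one, with H-3a, H-4, H-7 and H-7a all cis (CH2OPMB at C2, the carbonate oxygens at C3 and C4, and isopropyl at C5 on one face; C1=C6 TBS enol ether)
Conditions: 9 (5 equiv), BHT (cat.), toluene, sealed tube, 170 °C
Reagents that add atoms: none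
Why: The electron-rich (2Z,4E)-2-silyloxy diene and the cis-enediol carbonate combine in a concerted, suprafacial thermal [4+2] cycloaddition that forms C2–C3 and C4–C5 at once and leaves the C1=C6 silyl enol ether. The closest known reaction type is the Diels–Alder reaction of vinylene carbonate with 1,4-disubstituted butadienes at 150–200 °C, which gives all-cis adducts. The cyclohexene ring is closed by this cycloaddition, while the five-membered carbonate ring is carried in intact and only becomes cis-fused. The C3 and C4 oxygens are cis because the dienophile is cis, and endo approach of the carbonate under the diene places them cis to the two outside groups, CH2OPMB at C2 (from the Z enol ether) and isopropyl at C5 (from the E alkene), so the cis C4–O/C5-isopropyl relationship of the target is set; there is no absolute control and 10 is racemic. The step needs endo over exo selectivity, for which the known endo preference of vinylene carbonate stands, while regiochemistry is no issue because the dienophile is symmetrical and its two oxygens are told apart later by the C1 carbonyl.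

Step 5
Reactants: 10 rac-all-cis Diels–Alder adduct
Product: 12 rac-(4S,5S,6R)-6-[(tert-butyldimethylsilyl)oxy]-4-hydroxy-2-{[(4-methoxybenzyl)oxy]methyl}-5-(propan-2-yl)cyclohex-2-en-1-one, via silyloxy ketone carbonate 11 (not isolated)
Conditions: mCPBA, CH2Cl2, −20 → 0 °C; Me2S; then DBU, 0 °C → rt
Reagents that add atoms: 3-chloroperoxybenzoic acid (mCPBA), OOC(=O)c1cccc(Cl)c1
Why: Rubottom oxidation, in which the peracid epoxidises the C1=C6 silyl enol ether from the face opposite the four cis substituents and silyl migration gives the C6–OTBS ketone 11 with oxygen trans to isopropyl, after which DBU removes H-2 so that the C3 carbonate oxygen leaves (E1cB) and CO2 is lost, which gives the C2=C3 enone and the free C4 hydroxyl.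

Step 6
Reactants: 12 rac-(4S,5S,6R)-6-[(tert-butyldimethylsilyl)oxy]-4-hydroxy-2-{[(4-methoxybenzyl)oxy]methyl}-5-(propan-2-yl)cyclohex-2-en-1-one
Product: 13 (4S,5S,6R)-6-[(tert-butyldimethylsilyl)oxy]-2-{[(4-methoxybenzyl)oxy]methyl}-4-[(2-methylpropanoyl)oxy]-5-(propan-2-yl)cyclohex-2-en-1-one
Conditions: (R)-benzotetramisole [(R)-2-phenyl-2,3-dihydroimidazo[2,1-b][1,3]benzothiazole] (10 mol %), (iPrCO)2O (0.6 equiv), iPr2NEt, CHCl3, 0 °C; chromatographic removal of the unreacted mirror-image alcohol
Reagents that add atoms: 2-methylpropanoic anhydride (isobutyric anhydride), CC(C)C(=O)OC(=O)C(C)C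
Why: Acylative kinetic resolution by a chiral amidine acyl-transfer catalyst, in which the N-isobutyryl catalyst cation recognises the C2=C3 π system next to the carbinol and, by analogy with aryl and alkenyl carbinols, the (R)-catalyst should acylate the (4S) enantiomer faster, so that at most half of the material is taken on as ester 13 and no new stereocentre is formed.

Step 7
Reactants: 13 (4S,5S,6R)-6-[(tert-butyldimethylsilyl)oxy]-2-{[(4-methoxybenzyl)oxy]methyl}-4-[(2-methylpropanoyl)oxy]-5-(propan-2-yl)cyclohex-2-en-1-one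
Product: 14 (4S,5R,6R)-6-hydroxy-2-{[(4-methoxybenzyl)oxy]methyl}-4-[(2-methylpropanoyl)oxy]-5-(propan-2-yl)cyclohex-2-en-1-one (same spatial arrangement as 13; only the descriptor at C5 changes)
Conditions: HF·pyridine, pyridine, THF, 0 °C → rt
Reagents that add atoms: none
Why: Fluoride-mediated desilylation of the secondary TBS ether, to which the esters, the PMB ether and the enone are inert, while the trans 1,3-relationship of the C4 ester and the C6 hydroxyl disfavours acyl migration.

Step 8
Reactants: 15 2-[(4-methoxybenzyl)oxy]acetaldehyde; 16 ethyl 2-(triphenylphosphoranylidene)propanoate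
Product: 17 ethyl (E)-4-[(4-methoxybenzyl)oxy]-2-methylbut-2-enoate
Conditions: CH2Cl2, rt
Reagents that add atoms: none
Why: Wittig olefination with a stabilised α-branched ylide, which should give the (E)-trisubstituted enoate with the ester trans to CH2OPMB.

Step 9
Reactants: 17 ethyl (E)-4-[(4-methoxybenzyl)oxy]-2-methylbut-2-enoate
Product: 18 (E)-4-[(4-methoxybenzyl)oxy]-2-methylbut-2-enoic acid
Conditions: LiOH, THF/H2O, rt; then aq. HCl to pH 3
Reagents that add atoms: lithium hydroxide, [Li+].[OH-]
Why: Saponification of the ethyl ester, under which the PMB ether and the alkene geometry are stable.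

Step 10
Reactants: 14 (4S,5R,6R)-6-hydroxy-2-{[(4-methoxybenzyl)oxy]methyl}-4-[(2-methylpropanoyl)oxy]-5-(propan-2-yl)cyclohex-2-en-1-one; 18 (E)-4-[(4-methoxybenzyl)oxy]-2-methylbut-2-enoic acid
Product: 19 (4S,5S,6R)-6-({(2E)-4-[(4-methoxybenzyl)oxy]-2-methylbut-2-enoyl}oxy)-2-{[(4-methoxybenzyl)oxy]methyl}-4-[(2-methylpropanoyl)oxy]-5-(propan-2-yl)cyclohex-2-en-1-one
Conditions: MNBA (2-methyl-6-nitrobenzoic anhydride), DMAP, Et3N, CH2Cl2, rt
Reagents that add atoms: none
Why: Shiina esterification, in which the mixed anhydride formed from 18 acylates the hindered α-ketol under DMAP catalysis at room temperature, conditions mild enough to leave the C4 ester, the enone and the C6 configuration untouched.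

Step 11
Reactants: 19 bis-PMB diester
Product: 20 (4S,5S,6R)-2-(hydroxymethyl)-6-{[(2E)-4-hydroxy-2-methylbut-2-enoyl]oxy}-4-[(2-methylpropanoyl)oxy]-5-(propan-2-yl)cyclohex-2-en-1-one (CNP0254776.1)
Conditions: DDQ, CH2Cl2/pH 7 phosphate buffer, 0 °C → rt
Reagents that add atoms: none
Why: Oxidative cleavage of both PMB ethers by DDQ through benzylic hydride abstraction and hydrolysis of the oxocarbenium ions, which should leave the two esters, the enone and the three stereocentres unaffected under buffered conditions.

Compound list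
1 | but-3-en-2-one (methyl vinyl ketone) | CC(=O)C=C | starting material
2 | (4-methoxyphenyl)methanol | COc1ccc(CO)cc1 | starting material
3 | 4-[(4-methoxybenzyl)oxy]butan-2-one | CC(=O)CCOCc1ccc(OC)cc1 | intermediate
4 | 2-methylpropanal (isobutyraldehyde) | CC(C)C=O | starting material
5 | lithium aldolate: lithium 1-[(4-methoxybenzyl)oxy]-6-methyl-3-oxoheptan-5-olate (racemic, not isolated) | [Li+].[O-]C(CC(=O)CCOCc1ccc(OC)cc1)C(C)C | intermediate
6 | aldol mesylate: 1-[(4-methoxybenzyl)oxy]-6-methyl-3-oxoheptan-5-yl methanesulfonate (racemic, not isolated) | CC(C)C(OS(C)(=O)=O)CC(=O)CCOCc1ccc(OC)cc1 | intermediate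
7 | (E)-1-[(4-methoxybenzyl)oxy]-6-methylhept-4-en-3-one | CC(C)/C=C/C(=O)CCOCc1ccc(OC)cc1 | intermediate
8 | tert-butyl({(2Z,4E)-1-[(4-methoxybenzyl)oxy]-6-methylhepta-2,4-dien-3-yl}oxy)dimethylsilane | CC(C)/C=C/C(O[Si](C)(C)C(C)(C)C)=C/COCc1ccc(OC)cc1 | intermediate
9 | 1,3-dioxol-2-one (vinylene carbonate) | O=C1OC=CO1 | starting material
10 | rac-5-[(tert-butyldimethylsilyl)oxy]-4-{[(4-methoxybenzyl)oxy]methyl}-7-(propan-2-yl)-3a,4,7,7a-tetrahydro-1,3-benzodioxol-2-one, all four ring hydrogens cis (racemate, one enantiomer drawn) | CC(C)(C)[Si](C)(C)OC1=C[C@@H](C(C)C)[C@H]2OC(=O)O[C@H]2[C@H]1COCc3ccc(OC)cc3 | intermediate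
11 | rac-6-[(tert-butyldimethylsilyl)oxy]-4-{[(4-methoxybenzyl)oxy]methyl}-7-(propan-2-yl)hexahydro-1,3-benzodioxole-2,5-dione, H-3a, H-4, H-7 and H-7a cis, OTBS trans to isopropyl (racemate, one enantiomer drawn, not isolated) | O=C1[C@H](O[Si](C)(C)C(C)(C)C)[C@@H](C(C)C)[C@H]2OC(=O)O[C@H]2[C@H]1COCc3ccc(OC)cc3 | intermediate
12 | rac-(4S,5S,6R)-6-[(tert-butyldimethylsilyl)oxy]-4-hydroxy-2-{[(4-methoxybenzyl)oxy]methyl}-5-(propan-2-yl)cyclohex-2-en-1-one (racemate, one enantiomer drawn) | CC(C)(C)[Si](C)(C)O[C@H]1C(=O)C(COCc2ccc(OC)cc2)=C[C@H](O)[C@@H]1C(C)C | intermediate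
13 | (4S,5S,6R)-6-[(tert-butyldimethylsilyl)oxy]-2-{[(4-methoxybenzyl)oxy]methyl}-4-[(2-methylpropanoyl)oxy]-5-(propan-2-yl)cyclohex-2-en-1-one | CC(C)(C)[Si](C)(C)O[C@H]1C(=O)C(COCc2ccc(OC)cc2)=C[C@H](OC(=O)C(C)C)[C@@H]1C(C)C | intermediate
14 | (4S,5R,6R)-6-hydroxy-2-{[(4-methoxybenzyl)oxy]methyl}-4-[(2-methylpropanoyl)oxy]-5-(propan-2-yl)cyclohex-2-en-1-one | O[C@H]1C(=O)C(COCc2ccc(OC)cc2)=C[C@H](OC(=O)C(C)C)[C@@H]1C(C)C | intermediate
15 | 2-[(4-methoxybenzyl)oxy]acetaldehyde | COc1ccc(COCC=O)cc1 | starting material
16 | ethyl 2-(triphenylphosphoranylidene)propanoate | CCOC(=O)C(C)=P(c1ccccc1)(c1ccccc1)c1ccccc1 | starting material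
17 | ethyl (E)-4-[(4-methoxybenzyl)oxy]-2-methylbut-2-enoate | CCOC(=O)/C(C)=C/COCc1ccc(OC)cc1 | intermediate
18 | (E)-4-[(4-methoxybenzyl)oxy]-2-methylbut-2-enoic acid | OC(=O)/C(C)=C/COCc1ccc(OC)cc1 | intermediate
19 | (4S,5S,6R)-6-({(2E)-4-[(4-methoxybenzyl)oxy]-2-methylbut-2-enoyl}oxy)-2-{[(4-methoxybenzyl)oxy]methyl}-4-[(2-methylpropanoyl)oxy]-5-(propan-2-yl)cyclohex-2-en-1-one | C/C(=C\COCc1ccc(OC)cc1)C(=O)O[C@H]1C(=O)C(COCc2ccc(OC)cc2)=C[C@H](OC(=O)C(C)C)[C@@H]1C(C)C | intermediate
20 | (4S,5S,6R)-2-(hydroxymethyl)-6-{[(2E)-4-hydroxy-2-methylbut-2-enoyl]oxy}-4-[(2-methylpropanoyl)oxy]-5-(propan-2-yl)cyclohex-2-en-1-one | C/C(=C\CO)C(=O)O[C@H]1C(=O)C(CO)=C[C@H](OC(=O)C(C)C)[C@@H]1C(C)C | target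

Total step count: 11. Longest linear sequence: 9 steps (steps 1–7, 10 and 11); the side-chain acid takes 2 steps (8 and 9).

Steps most likely to fail

The cycloaddition of step 4 may fail through insufficient reactivity of the dienophile towards a diene substituted at both termini, thermal loss of the silyl enol ether, or erosion of endo selectivity. The fallback builds the ring by an amine-catalysed Michael addition/aldol condensation instead. It sets out from enone 7, which with (tert-butyldimethylsilyloxy)acetaldehyde, a diarylprolinol silyl ether (the enantiomer that gives C5 as in the target) and an acid co-catalyst would give the 4-silyloxy-5-isopropylcyclohexenone F1, with C4–O expected trans to isopropyl. Kinetic deprotonation at C6 (LDA, −78 °C) and oxidation with a sulfonyloxaziridine would give the 6-hydroxy ketone F2, with OH trans to isopropyl. Shiina esterification with 18 would give the ester F3, and HF·pyridine the C4 alcohol F4. A Mitsunobu reaction with isobutyric acid, with inversion at C4, comes back to the route at 19 and makes the resolution unnecessary.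

The resolution of step 6 may fail through poor discrimination between the enantiomers or slow acyl transfer to the hindered, pseudoaxial C4 hydroxyl. The fallback sets out from 12, which is esterified completely with isobutyryl chloride and pyridine to the racemate, that is 13 together with the mirror-image isobutyrate F5. Preparative chromatography on a chiral stationary phase (SFC) then removes F5 and comes back to the route at 13.

The esterification of step 10 may fail through slow acylation of the hindered α-ketol, with deconjugation of the activated enoate or base-induced loss of the C4 ester as competing processes. The fallback sets out from 14, which is coupled (DIC, catalytic DMAP) with 2-(diethoxyphosphoryl)propanoic acid to the phosphonate ester F6. A Horner–Wadsworth–Emmons reaction with aldehyde 15 (LiCl, iPr2NEt, MeCN) then builds the (E)-enoate in place and comes back to the route at 19.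

Further compounds
F1 | step 4 | 4-[(tert-butyldimethylsilyl)oxy]-2-{[(4-methoxybenzyl)oxy]methyl}-5-(propan-2-yl)cyclohex-2-en-1-one, C5 as in the target, C4–O trans to isopropyl | C1C(=O)C(COCc2ccc(OC)cc2)=C[C@@H](O[Si](C)(C)C(C)(C)C)[C@@H]1C(C)C
F2 | step 4 | 6-hydroxy derivative of F1, OH trans to isopropyl | O[C@H]1C(=O)C(COCc2ccc(OC)cc2)=C[C@@H](O[Si](C)(C)C(C)(C)C)[C@@H]1C(C)C
F3 | step 4 | C6 (2E)-4-[(4-methoxybenzyl)oxy]-2-methylbut-2-enoate of F2 | C/C(=C\COCc1ccc(OC)cc1)C(=O)O[C@H]1C(=O)C(COCc2ccc(OC)cc2)=C[C@@H](O[Si](C)(C)C(C)(C)C)[C@@H]1C(C)C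
F4 | step 4 | C4 alcohol from F3, OH trans to isopropyl | C/C(=C\COCc1ccc(OC)cc1)C(=O)O[C@H]1C(=O)C(COCc2ccc(OC)cc2)=C[C@@H](O)[C@@H]1C(C)C
F5 | step 6 | mirror image of 13, (4R,5R,6S)-6-[(tert-butyldimethylsilyl)oxy]-2-{[(4-methoxybenzyl)oxy]methyl}-4-[(2-methylpropanoyl)oxy]-5-(propan-2-yl)cyclohex-2-en-1-one | CC(C)(C)[Si](C)(C)O[C@@H]1C(=O)C(COCc2ccc(OC)cc2)=C[C@@H](OC(=O)C(C)C)[C@H]1C(C)C
F6 | step 10 | C6 2-(diethoxyphosphoryl)propanoate of 14 (mixture at the phosphonate carbon) | CCOP(=O)(OCC)C(C)C(=O)O[C@H]1C(=O)C(COCc2ccc(OC)cc2)=C[C@H](OC(=O)C(C)C)[C@@H]1C(C)C
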